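**Plan**

1. Retrosynthesis: the seven O–methyl bonds are cut first, then the ether bond from the ring D oxygen to ring E, then the two dioxin C–O bonds on the ring D side (one by Ullmann coupling, one by SNAr). Last come two ring B C–C bonds: the bond between the carbon bearing the dibenzofuran oxygen and the carbon attached to ring A, and the bond between the two dioxin carbons.
2. Enabling feature: in ring B the dibenzofuran oxygen and one dioxin oxygen stand para to each other, and the carbon next to the dibenzofuran-oxygen carbon carries ring A. A 2-aryloxyfuran leaves exactly this pattern when it adds an alkyne across its 2- and 5-positions and its oxygen bridge opens.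
3. Forward, first half: a ring A salicylaldehyde is joined through oxygen to a 3-methoxyfuran unit, the formyl group becomes an alkynylboronate, and one thermal cascade closes ring B and the five-membered oxygen ring. Boron marks the second dioxin carbon of ring B.
4. Forward, second half: ring D is attached at the ring B hydroxyl set free by the cascade, boron and the ring D formyl group are oxidised to hydroxyls, the dioxin is closed, ring E is added and the methyl ethers are cleaved.
5. Stereochemistry: the target has no stereocentre; the only stereogenic species are transient racemic intermediates of the cascade.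

Key step: step 8

Remark (naming): ring A is the outer dioxygenated benzene ring of the dibenzofuran, ring B the central benzene ring fused to both the furan and the dioxin, ring D the second benzene ring of the dioxin, and ring E the 3,5-dihydroxyphenyl group. The dioxin oxygen on the ring B carbon para to the dibenzofuran-oxygen carbon is called the para dioxin oxygen. The one on the ring B carbon next to the ring A-bearing carbon is called the bay dioxin oxygen. On ring D the para dioxin oxygen sits beside the carbon that carries the ring E aryloxy group, and the bay dioxin oxygen sits beside a hydroxyl-bearing carbon. Positions in furan and dibenzofuran intermediates follow the ring numbering of their names.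

Remark (assumptions): all seven phenols are carried as methyl ethers. The pinacol boronate serves as a masked hydroxyl that tells the two future dioxin carbons of ring B apart and is oxidised after ring D is attached. The 2-aryloxy-4-methoxyfuran intermediates are acid-labile and are handled on triethylamine-deactivated silica. 3-Methoxyfuran and 2-fluoro-4,6-dimethoxybenzaldehyde are taken as catalogue compounds.

**Route**

Step 1
Reactants: 1 3-methoxyfuran
Product: 3 methyl 3-methoxyfuran-2-carboxylate, via 2-lithio-3-methoxyfuran 2 (not isolated)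
Conditions: n-BuLi, THF, −78 to 0 °C; then ClCO2Me, −78 °C
Reagents that add atoms: methyl chloroformate, COC(=O)Cl
Why: Directed α-lithiation (the 2-position is both next to the ring oxygen and ortho to the methoxy group) followed by acylation of the furyllithium with a chloroformate.

Step 2
Reactants: 3 methyl 3-methoxyfuran-2-carboxylate
Product: 5 methyl 5-bromo-3-methoxyfuran-2-carboxylate, via 5-chloromagnesio furoate 4 (not isolated)
Conditions: TMPMgCl·LiCl (TMP = 2,2,6,6-tetramethylpiperidide), THF, −30 °C; then BrCl2C–CCl2Br, −30 °C to rt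
Reagents that add atoms: 1,2-dibromo-1,1,2,2-tetrachloroethane, BrC(Cl)(Cl)C(Cl)(Cl)Br
Why: Ester-tolerant magnesiation of a furan-2-carboxylate at its only free α-position (the 5-position) with TMPMgCl·LiCl, then electrophilic bromination of the furylmagnesium species.

Step 3
Reactants: 5 methyl 5-bromo-3-methoxyfuran-2-carboxylate; 6 2-hydroxy-4,6-dimethoxybenzaldehyde
Product: 7 methyl 5-(2-formyl-3,5-dimethoxyphenoxy)-3-methoxyfuran-2-carboxylate
Conditions: CuI (10 mol %), picolinic acid (20 mol %), K3PO4, DMSO, 90 °C
Reagents that add atoms: none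
Why: Ullmann-type CuI-catalysed O-arylation of a phenol by a heteroaryl bromide that the conjugated 2-ester also activates toward addition–elimination, the known way to 5-aryloxy-2-furoates.

Step 4
Reactants: 7 methyl 5-(2-formyl-3,5-dimethoxyphenoxy)-3-methoxyfuran-2-carboxylate
Product: 8 5-(2-formyl-3,5-dimethoxyphenoxy)-3-methoxyfuran-2-carboxylic acid
Conditions: LiOH, THF/H2O, rt to 40 °C; then 1 M HCl to pH 3, 0 °C
Reagents that add atoms: lithium hydroxide, [Li+].[OH-]
Why: Ester saponification at the ester carbonyl; the 5-aryloxy ether should stay intact, as it does in other 5-aryloxy-2-furoates.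

Step 5
Reactants: 8 5-(2-formyl-3,5-dimethoxyphenoxy)-3-methoxyfuran-2-carboxylic acid
Product: 9 2,4-dimethoxy-6-[(4-methoxyfuran-2-yl)oxy]benzaldehyde
Conditions: Ag2CO3 (10 mol %), DMSO, 110 °C; NaHCO3 work-up
Reagents that add atoms: none
Why: Ag2CO3-catalysed protodecarboxylation of a heteroaromatic 2-carboxylic acid, eased by the 3-methoxy and 5-aryloxy donors that favour ipso-protonation; decarboxylation of 5-aryloxy-2-furoic acids is the classical entry to 2-aryloxyfurans.

Step 6
Reactants: 9 2,4-dimethoxy-6-[(4-methoxyfuran-2-yl)oxy]benzaldehyde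
Product: 10 2-(2-ethynyl-3,5-dimethoxyphenoxy)-4-methoxyfuran
Conditions: dimethyl (1-diazo-2-oxopropyl)phosphonate, K2CO3, MeOH, 0 °C to rt
Reagents that add atoms: dimethyl (1-diazo-2-oxopropyl)phosphonate, CC(=O)C(=[N+]=[N-])P(=O)(OC)OC
Why: Seyferth–Gilbert homologation in its Ohira–Bestmann form turns the aryl aldehyde into the terminal alkyne under basic methanolic conditions that the acid-labile furan should tolerate.

Step 7
Reactants: 10 2-(2-ethynyl-3,5-dimethoxyphenoxy)-4-methoxyfuran
Product: 13 2-[3,5-dimethoxy-2-(pinacolborylethynyl)phenoxy]-4-methoxyfuran, via lithium acetylide 11 (not isolated), via lithium alkynylborate 12 (not isolated)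
Conditions: n-BuLi (1.0 equiv), THF, −78 °C; i-PrOBpin, −78 °C; then HCl·Et2O (1.0 equiv), −78 °C to rt; filtration under Ar, no aqueous work-up, used crude
Reagents that add atoms: 2-isopropoxy-4,4,5,5-tetramethyl-1,3,2-dioxaborolane, CC(C)OB1OC(C)(C)C(C)(C)O1
Why: Standard deprotonation–borylation of a terminal alkyne (far more acidic than the furan C–H bonds): the acetylide adds to the isopropoxyboronate and one equivalent of anhydrous acid releases the alkynyl pinacolboronate.

Step 8
Reactants: 13 2-[3,5-dimethoxy-2-(pinacolborylethynyl)phenoxy]-4-methoxyfuran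
Product: 16 3,7,9-trimethoxy-1-(4,4,5,5-tetramethyl-1,3,2-dioxaborolan-2-yl)dibenzo[b,d]furan-2-ol, via oxanorbornadiene cycloadduct 14 (not isolated), via ring-opened zwitterion 15 (not isolated)
Conditions: o-dichlorobenzene (0.02 M), 2,6-lutidine (0.2 equiv), BHT (5 mol %), Ar, 150 °C, sealed tube
Reagents that add atoms: none
Why: Proposed new method: the electron-rich 2-aryloxy-4-methoxyfuran should add its ortho-tethered alkynylboronate in a thermal intramolecular [4+2] cycloaddition to give oxanorbornadiene 14, whose bridge C–O bond at the aryloxy-bearing bridgehead then ionises to zwitterion 15 (cation stabilised by the aryloxy oxygen and, through the enol ether, by the methoxy group) before loss of the proton from the oxygen-bearing carbon aromatises ring B. The closest known reactions are the intramolecular Diels–Alder reaction of 2-heteroatom-substituted furans with alkynes on a three-atom tether, which open to para-substituted phenols, and the benzannulation of 2-alkoxyfurans with alkynes or arynes to 4-alkoxyphenols; alkynyl pinacolboronates are established 2π partners in thermal cycloadditions. Ring B closes by the [4+2] event itself (the four furan carbons as the diene, the alkyne as the dienophile), and the five-membered oxygen ring closes in the same event in a 5-exo-dig sense because the O–aryl tether joins the aryloxy-bearing furan carbon to the inner alkyne carbon. No stereocentre remains in the product; the bridgeheads of 14 and the carbinol carbon of 15 are transient and racemic. The step needs one regiochemistry of addition, which the tether enforces (inner alkyne carbon to the aryloxy-bearing furan carbon, boron-bearing carbon to the unsubstituted furan α-carbon), and one direction of bridge opening, which the aryloxy group secures so that the free hydroxyl appears only beside the boron-bearing carbon; acid-free anhydrous conditions should protect the furan and the C–B bond.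

Step 9
Reactants: 17 2-fluoro-4,6-dimethoxybenzaldehyde
Product: 18 3-bromo-2-fluoro-4,6-dimethoxybenzaldehyde
Conditions: NBS, MeCN, 0 °C to rt
Reagents that add atoms: N-bromosuccinimide, O=C1CCC(=O)N1Br
Why: Electrophilic aromatic bromination at the position between the fluorine and a methoxy group, which is para to the other methoxy group; 1-halo-3,5-dialkoxyarenes favour this site over the more hindered position flanked by the two methoxy groups.

Step 10
Reactants: 16 3,7,9-trimethoxy-1-(4,4,5,5-tetramethyl-1,3,2-dioxaborolan-2-yl)dibenzo[b,d]furan-2-ol; 18 3-bromo-2-fluoro-4,6-dimethoxybenzaldehyde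
Product: 19 3-bromo-4,6-dimethoxy-2-{[3,7,9-trimethoxy-1-(pinacolboryl)dibenzofuran-2-yl]oxy}benzaldehyde
Conditions: Cs2CO3, 4 Å MS, DMF, 70 °C
Reagents that add atoms: none
Why: Nucleophilic aromatic substitution (SNAr) of the fluoride ortho to the formyl group by the phenoxide of 16, helped inductively by the neighbouring bromine; anhydrous carbonate should leave the aryl–boron bond intact.

Step 11
Reactants: 19 3-bromo-4,6-dimethoxy-2-{[3,7,9-trimethoxy-1-(pinacolboryl)dibenzofuran-2-yl]oxy}benzaldehyde
Product: 21 2-(2-bromo-6-hydroxy-3,5-dimethoxyphenoxy)-3,7,9-trimethoxydibenzofuran-1-ol, via aryl formate phenol 20 (not isolated)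
Conditions: mCPBA (2.5 equiv), CH2Cl2, 0 °C to rt; then Et3N, MeOH, rt
Reagents that add atoms: 3-chloroperoxybenzoic acid, OOC(=O)c1cccc(Cl)c1
Why: Peracid oxidation of the aryl–boron bond to the phenol, combined with Baeyer–Villiger (Dakin-type) oxidation of the electron-rich aldehyde to the aryl formate, which mild methanolysis cleaves; the non-basic oxidation medium avoids Smiles migration while the formyl group is still present.

Step 12
Reactants: 21 2-(2-bromo-6-hydroxy-3,5-dimethoxyphenoxy)-3,7,9-trimethoxydibenzofuran-1-ol
Product: 22 pentamethyl ether dioxin phenol (fully cyclised benzofuro-fused dibenzo-1,4-dioxin; the only free hydroxyl is on ring D, ortho to the para dioxin oxygen; methoxy groups on the other two oxygenated ring D carbons, on ring B and on both oxygenated ring A carbons)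
Conditions: CuI (20 mol %), N,N-dimethylglycine (40 mol %), Cs2CO3, 1,4-dioxane, 100 °C
Reagents that add atoms: none
Why: Intramolecular Ullmann diaryl ether synthesis, the classical closure of 2-(2-bromophenoxy)phenols to dibenzo-1,4-dioxins; only the hydroxyl at position 1 of the dibenzofuran can reach the brominated ring D carbon in a six-membered closure, and the electron-rich ring D should not undergo Smiles rearrangement.

Step 13
Reactants: 22 pentamethyl ether dioxin phenol; 23 (3,5-dimethoxyphenyl)boronic acid
Product: 24 heptamethyl ether of the target (22 with a 3,5-dimethoxyphenyl group on its free ring D oxygen)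
Conditions: Cu(OAc)2 (1.5 equiv), pyridine, 4 Å MS, CH2Cl2, air, rt
Reagents that add atoms: none
Why: Chan–Lam coupling of a phenol with an unhindered arylboronic acid, a reaction known to tolerate phenols flanked by two ortho substituents.

Step 14
Reactants: 24 heptamethyl ether of the target
Product: 25 CNP0256302.0 (the heptaphenol)
Conditions: BBr3 (excess), CH2Cl2, −78 °C to rt; then H2O, 0 °C, under Ar
Reagents that add atoms: none
Why: Lewis-acid cleavage of aryl methyl ethers with BBr3; the diaryl ether, dioxin and furan C–O bonds have no sp3 carbon for bromide attack and should survive.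

**Compound list**

1 | 3-methoxyfuran | COc1ccoc1 | starting material
2 | 2-lithio-3-methoxyfuran (formed in the flask) | [Li]c1occc1OC | intermediate
3 | methyl 3-methoxyfuran-2-carboxylate | COC(=O)c1occc1OC | intermediate
4 | methyl 5-(chloromagnesio)-3-methoxyfuran-2-carboxylate (formed in the flask) | COC(=O)c1oc([Mg]Cl)cc1OC | intermediate
5 | methyl 5-bromo-3-methoxyfuran-2-carboxylate | COC(=O)c1oc(Br)cc1OC | intermediate
6 | 2-hydroxy-4,6-dimethoxybenzaldehyde | COc1cc(O)c(C=O)c(OC)c1 | starting material
7 | methyl 5-(2-formyl-3,5-dimethoxyphenoxy)-3-methoxyfuran-2-carboxylate | COC(=O)c1oc(Oc2cc(OC)cc(OC)c2C=O)cc1OC | intermediate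
8 | 5-(2-formyl-3,5-dimethoxyphenoxy)-3-methoxyfuran-2-carboxylic acid | OC(=O)c1oc(Oc2cc(OC)cc(OC)c2C=O)cc1OC | intermediate
9 | 2,4-dimethoxy-6-[(4-methoxyfuran-2-yl)oxy]benzaldehyde | COc1coc(Oc2cc(OC)cc(OC)c2C=O)c1 | intermediate
10 | 2-(2-ethynyl-3,5-dimethoxyphenoxy)-4-methoxyfuran | COc1coc(Oc2cc(OC)cc(OC)c2C#C)c1 | intermediate
11 | lithium acetylide of 10 (formed in the flask) | COc1coc(Oc2cc(OC)cc(OC)c2C#C[Li])c1 | intermediate
12 | lithium alkynyl(isopropoxy)(pinacolato)borate (formed in the flask) | [Li+].COc1coc(Oc2cc(OC)cc(OC)c2C#C[B-]2(OC(C)C)OC(C)(C)C(C)(C)O2)c1 | intermediate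
13 | 2-[3,5-dimethoxy-2-(pinacolborylethynyl)phenoxy]-4-methoxyfuran (key-step precursor) | COc1cc(OC)c(C#CB2OC(C)(C)C(C)(C)O2)c(Oc2cc(OC)co2)c1 | intermediate
14 | oxanorbornadiene cycloadduct (racemic; oxygen bridge between the aryloxy-bearing carbon and the CH carbon next to the boron-bearing alkene carbon; formed in the flask) | COc1cc(OC)c2c(c1)OC13OC(C(B4OC(C)(C)C(C)(C)O4)=C21)C(OC)=C3 | intermediate
15 | ring-opened oxocarbenium alkoxide zwitterion (racemic; formed in the flask) | COC1=CC2=[O+]c3cc(OC)cc(OC)c3C2=C(B2OC(C)(C)C(C)(C)O2)C1[O-] | intermediate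
16 | 3,7,9-trimethoxy-1-(4,4,5,5-tetramethyl-1,3,2-dioxaborolan-2-yl)dibenzo[b,d]furan-2-ol (key-step product) | COc1cc2oc3cc(OC)cc(OC)c3c2c(B2OC(C)(C)C(C)(C)O2)c1O | intermediate
17 | 2-fluoro-4,6-dimethoxybenzaldehyde | COc1cc(F)c(C=O)c(OC)c1 | starting material
18 | 3-bromo-2-fluoro-4,6-dimethoxybenzaldehyde | COc1cc(OC)c(C=O)c(F)c1Br | intermediate
19 | 3-bromo-4,6-dimethoxy-2-{[3,7,9-trimethoxy-1-(pinacolboryl)dibenzofuran-2-yl]oxy}benzaldehyde | COc1cc2oc3cc(OC)cc(OC)c3c2c(B2OC(C)(C)C(C)(C)O2)c1Oc1c(C=O)c(OC)cc(OC)c1Br | intermediate
20 | 3-bromo-2-[(1-hydroxy-3,7,9-trimethoxydibenzofuran-2-yl)oxy]-4,6-dimethoxyphenyl formate (formed in the flask) | COc1cc2oc3cc(OC)cc(OC)c3c2c(O)c1Oc1c(OC=O)c(OC)cc(OC)c1Br | intermediate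
21 | 2-(2-bromo-6-hydroxy-3,5-dimethoxyphenoxy)-3,7,9-trimethoxydibenzofuran-1-ol | COc1cc2oc3cc(OC)cc(OC)c3c2c(O)c1Oc1c(O)c(OC)cc(OC)c1Br | intermediate
22 | pentamethyl ether dioxin phenol (free hydroxyl on ring D ortho to the para dioxin oxygen; methoxy on the other two oxygenated ring D carbons, on ring B and on both oxygenated ring A carbons) | Oc1c(OC)cc(OC)c2c1Oc1c(OC)cc3oc4cc(OC)cc(OC)c4c3c1O2 | intermediate
23 | (3,5-dimethoxyphenyl)boronic acid | COc1cc(OC)cc(B(O)O)c1 | starting material
24 | heptamethyl ether of the target | COc1cc(OC)cc(Oc2c(OC)cc(OC)c3c2Oc2c(OC)cc4oc5cc(OC)cc(OC)c5c4c2O3)c1 | intermediate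
25 | CNP0256302.0 | Oc1cc(O)cc(Oc2c(O)cc(O)c3c2Oc2c(O)cc4oc5cc(O)cc(O)c5c4c2O3)c1 | target

**Step count and risks**

Total: 14 steps. Longest linear sequence: 13 steps (steps 1–8 and 10–14; step 9 prepares the ring D partner).

Steps most likely to fail:

1. Step 8 (proposed new method). Thermal decomposition of the very electron-rich furan, or loss of boron from the alkyne, may outrun the cycloaddition. The fallback sets out from 23, builds ring B by the classical quinone route and lets a formyl carbon take the marking role of boron. Boronic acid 23 is oxidised (H2O2, THF/H2O) to 3,5-dimethoxyphenol F1, which is also a catalogue compound. F1 is condensed under acid (AcOH, catalytic H2SO4) with 2-methoxy-1,4-benzoquinone F2. Conjugate arylation at the quinone carbon para to the methoxy-bearing carbon, then cyclodehydration, should give 3,7,9-trimethoxydibenzo[b,d]furan-2-ol F3. MgCl2-mediated ortho-formylation (MgCl2, Et3N, paraformaldehyde; Casnati–Skattebøl) at position 1, the only free position ortho to the hydroxyl, gives 2-hydroxy-3,7,9-trimethoxydibenzo[b,d]furan-1-carbaldehyde F4. SNAr with 18 (Cs2CO3, DMF) gives 2-(6-bromo-2-formyl-3,5-dimethoxyphenoxy)-3,7,9-trimethoxydibenzo[b,d]furan-1-carbaldehyde F5. Double Baeyer–Villiger oxidation with mCPBA and methanolysis returns to the route at 21.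

2. Step 10. The hindered ortho-boryl phenoxide may lose boron, or react too slowly, before the singly activated fluoride is displaced. The fallback sets out from 17 and 16 and uses a doubly activated, symmetric electrophile. Rieche formylation of 17 (Cl2CHOMe, TiCl4), directed para to a methoxy group and away from the position flanked by both methoxy groups, gives 2-fluoro-4,6-dimethoxybenzene-1,3-dicarbaldehyde F6, whose fluoride lies between two formyl groups. F6 should react with 16 near room temperature to give 2-{[3,7,9-trimethoxy-1-(pinacolboryl)dibenzofuran-2-yl]oxy}-4,6-dimethoxybenzene-1,3-dicarbaldehyde F7. Boron would not survive the peracid step, so it is exchanged for bromine (CuBr2, MeOH/H2O, bromodeboronation) to give 2-[(1-bromo-3,7,9-trimethoxydibenzofuran-2-yl)oxy]-4,6-dimethoxybenzene-1,3-dicarbaldehyde F8. Double Baeyer–Villiger oxidation with mCPBA and methanolysis give the symmetric 2-[(1-bromo-3,7,9-trimethoxydibenzofuran-2-yl)oxy]-4,6-dimethoxybenzene-1,3-diol F9. Intramolecular Ullmann coupling (CuI, N,N-dimethylglycine, Cs2CO3) of either hydroxyl with the ring B bromide returns to the route at 22.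

3. Step 5. The furan being formed may be destroyed under the decarboxylation conditions by protonation and hydrolytic loss of the aryloxy group, or by polymerisation. The fallback sets out from 5 and moves the decarboxylation ahead of the ether formation. Bromo ester 5 is saponified (LiOH) to 5-bromo-3-methoxyfuran-2-carboxylic acid F10 and decarboxylated (Cu2O, quinoline, heat) to the volatile 2-bromo-4-methoxyfuran F11. F11 is coupled at once with phenol 6 (CuI, picolinic acid, K3PO4, DMSO) to return to the route at 9.

Further compounds
F1 | step 8 | 3,5-dimethoxyphenol | COc1cc(O)cc(OC)c1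
F2 | step 8 | 2-methoxy-1,4-benzoquinone | COC1=CC(=O)C=CC1=O
F3 | step 8 | 3,7,9-trimethoxydibenzo[b,d]furan-2-ol | COc1cc2oc3cc(OC)cc(OC)c3c2cc1O
F4 | step 8 | 2-hydroxy-3,7,9-trimethoxydibenzo[b,d]furan-1-carbaldehyde | COc1cc2oc3cc(OC)cc(OC)c3c2c(C=O)c1O
F5 | step 8 | 2-(6-bromo-2-formyl-3,5-dimethoxyphenoxy)-3,7,9-trimethoxydibenzo[b,d]furan-1-carbaldehyde | COc1cc2oc3cc(OC)cc(OC)c3c2c(C=O)c1Oc1c(C=O)c(OC)cc(OC)c1Br
F6 | step 10 | 2-fluoro-4,6-dimethoxybenzene-1,3-dicarbaldehyde | COc1cc(OC)c(C=O)c(F)c1C=O
F7 | step 10 | 2-{[3,7,9-trimethoxy-1-(pinacolboryl)dibenzofuran-2-yl]oxy}-4,6-dimethoxybenzene-1,3-dicarbaldehyde | COc1cc2oc3cc(OC)cc(OC)c3c2c(B2OC(C)(C)C(C)(C)O2)c1Oc1c(C=O)c(OC)cc(OC)c1C=O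
F8 | step 10 | 2-[(1-bromo-3,7,9-trimethoxydibenzofuran-2-yl)oxy]-4,6-dimethoxybenzene-1,3-dicarbaldehyde | COc1cc2oc3cc(OC)cc(OC)c3c2c(Br)c1Oc1c(C=O)c(OC)cc(OC)c1C=O
F9 | step 10 | 2-[(1-bromo-3,7,9-trimethoxydibenzofuran-2-yl)oxy]-4,6-dimethoxybenzene-1,3-diol | COc1cc2oc3cc(OC)cc(OC)c3c2c(Br)c1Oc1c(O)c(OC)cc(OC)c1O
F10 | step 5 | 5-bromo-3-methoxyfuran-2-carboxylic acid | COc1cc(Br)oc1C(=O)O
F11 | step 5 | 2-bromo-4-methoxyfuran | COc1coc(Br)c1
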